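(The data were computed for an exercise; noise was put on by code.)

A small charge of starting material meets coupling partner in a closed, stirred flask, and you want the single product left after two reaction times.

| setting | birch | maple | oak | south | south-west |
|---|---|---|---|---|---|
| starting material | 0.14 M | 0.22 M | 0.10 M | 0.10 M | 0.10 M |
| coupling partner | 0.12 M | 0.12 M | 0.24 M | 0.120 M | 0.120 M |
| remark | run made earlier | run made earlier | run made earlier |  |  |
| time |  |  |  | 30 min | 15 min |

| run | time / min | single product / % |
|---|---|---|
| birch | 1.33 | 7 |
| birch | 2.00 | 8 |
| birch | 3.00 | 9 |
| birch | 4.00 | 11 |
| birch | 6.00 | 11 |
| birch | 10.0 | 8 |
| birch | 15.0 | 6 |
| maple | 0.833 | 4 |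
| maple | 2.50 | 8 |
| maple | 4.00 | 11 |
| maple | 6.00 | 8 |
| maple | 10.0 | 5 |
| maple | 12.0 | 5 |
| maple | 15.0 | 3 |
| oak | 1.33 | 9 |
| oak | 4.00 | 15 |
| oak | 8.00 | 9 |
| oak | 10.0 | 6 |
| oak | 15.0 | 2 |

(scatter of a reading: 1.5 percentage points)

* which of the two there is more of at the end, south (single product / over-reaction product)
* which of the two there is more of at the end, south-west (single product / over-reaction product)
* how much single product is there at the end, in percent of the starting material charged: south
* how much single product is there at the end, in percent of the starting material charged: south-west

- a reading or a percentage of single product counts all its forms, free or not

Follow one molecule of single product: it forms, then moves on, and I take its chance of surviving to halve with each survival half-life, a first-order half-life. Oak has the starting material of south-west and twice its coupling partner, and oak's tail falls faster than birch's: from 9% at 8.00 min to 2% at 15.0 min. That reads as a survival half-life of 3.23 min, roughly, given a scatter of 1.5 percentage points and given that fresh single product still enters that tail.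

This is far shorter than 15 min, so in south-west nearly all of what forms at the start has moved on by the end, and I expect over-reaction product ahead in both flasks. Birch, with the same coupling partner, read 6% at that time, which I take for south-west. Over the extra time in south, I reckon that 3.98% of that stock survives, which leaves 0.239% for south, before adding later single product.

The forecast says of single product that “it is consumed faster than it forms”, and it gives over-reaction product as the larger for south with 4% of single product, and over-reaction product as the larger for south-west with 7% of single product, the last above my figure.

South-west gives 4.29% of single product against 21.5% of over-reaction product; south gives 0.816% against 27.8%. Read as early as 10.9 min, south's single product has moved by 6 points, while a charge of starting material moved at least as far as 0.0125 M down and 0.80 M up stays within that.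

    starting material + coupling partner → single product (k = 0.620 L mol⁻¹ min⁻¹)
    starting material + coupling partner → other mono adduct (k = 1.20 L mol⁻¹ min⁻¹)
    coupling partner + single product → double product (k = 0.00900 L mol⁻¹ min⁻¹)
    coupling partner + other mono adduct → double product (k = 1.00 L mol⁻¹ min⁻¹)
    single product → over-reaction product (k = 0.230 min⁻¹)
    coupling partner → decomposition product (k = 8.20 × 10⁻⁵ min⁻¹)
    starting material + single product ⇌ idle adduct, settled at all times (K = 6.00 L mol⁻¹)

Now read the south-west flask at 1.0 h, with its time the one change. South's 0.816% is the same mixture at 30 min, and the extra time leaves a survival chance of 0.159%. That stock therefore comes to 0.00130% by my reckoning. The flask shows more than that: 0.0933% of single product beside 29.8% of over-reaction product.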